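The C50 polyene is split at C11=C12 and C11′=C12′ into a C10 dialdehyde and two identical C20 end groups, and each end group rests on cutting the C1–C6 bond of its ring A (C1 to C6). In the ring, C2 bears H, the gem-dimethyl carbon C1, C3 and the CH2 of the five-carbon arm, which is the pattern around C4 of (R)-limonene. The key step protonates the isopropenyl group of an acyclic trienone ester, made from limonene oxide with that centre in place, and the C5=C6 alkene of its dienone captures the C1 cation. One operation closes ring A, creates the gem-dimethyl carbon and places the ring alkene, while C2 is carried through.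

Key step: step 5

Remarks on the chemistry:
- Assumption: the commercial cis/trans mixture of (+)-limonene 1,2-oxide, which keeps the (4R) centre of (R)-limonene, is the starting material; both epoxide diastereomers give the same keto aldehyde in step 1.
- Numbering: ring atoms C1–C6 and chain atoms C7–C15 follow carotenoid usage. Acyclic compounds are named by their own chain, so the chain bond C8=C9 of 12 is the later ring bond C5=C6.
- Precursor design: the arm stays a conjugated methyl ester until the last step. It is O-protonated and inert in the acid of step 5, it cannot be scrambled by methoxide in steps 4 and 8, and a free allylic alcohol would not survive steps 5 and 7. Compound 12 is used together with its 8Z isomer, because step 5 erases that geometry.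

Step 1
Reactants: 1 (4R)-limonene 1,2-oxide (cis/trans mixture)
Product: 3 (3R)-6-oxo-3-(prop-1-en-2-yl)heptanal, via 1,2-diol 2 (not isolated)
Conditions: H5IO6 (1.1 equiv), THF/H2O, 0 °C to rt
Reagents that add atoms: water, O
Why: Acid-promoted epoxide hydrolysis followed by Malaprade glycol cleavage in one flask, in which both epoxide diastereomers converge and the stereocentre, β to the new aldehyde and not enolizable, passes through unchanged.

Step 2
Reactants: 3 (3R)-6-oxo-3-(prop-1-en-2-yl)heptanal; 4 methyl 2-(triphenylphosphoranylidene)propanoate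
Product: 5 methyl (2E,5R)-2-methyl-8-oxo-5-(prop-1-en-2-yl)non-2-enoate
Conditions: CH2Cl2, 0 °C to rt
Reagents that add atoms: methyl 2-(triphenylphosphoranylidene)propanoate (4), COC(=O)C(C)=P(c1ccccc1)(c1ccccc1)c1ccccc1
Why: Wittig olefination with a stabilized ylide, which reacts with the aldehyde and leaves the methyl ketone alone under neutral conditions (no aldol of the 1,6-dicarbonyl compound) and should give the (E)-enoate under the usual thermodynamic control of ester ylides.

Step 3
Reactants: 5 methyl (2E,5R)-2-methyl-8-oxo-5-(prop-1-en-2-yl)non-2-enoate; 6 ethynylmagnesium bromide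
Product: 7 methyl (2E,5R)-8-hydroxy-2,8-dimethyl-5-(prop-1-en-2-yl)dec-2-en-9-ynoate (both C8 epimers)
Conditions: THF, −20 to 0 °C; aq. NH4Cl
Reagents that add atoms: ethynylmagnesium bromide (6), C#C[Mg]Br
Why: Grignard 1,2-addition of an acetylide to the methyl ketone, which is far more electrophilic than the α-methyl enoate at this temperature; the carbinol centre forms as both epimers, which does not matter because it becomes sp2 in step 4.

Step 4
Reactants: 7 methyl (2E,5R)-8-hydroxy-2,8-dimethyl-5-(prop-1-en-2-yl)dec-2-en-9-ynoate; 8 2-methoxypropene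
Product: 12 methyl (2E,5R,8E,10E)-2,8-dimethyl-12-oxo-5-(prop-1-en-2-yl)trideca-2,8,10-trienoate, via mixed ketal 9 (not isolated), via propargyl isopropenyl ether 10 (not isolated), via allenyl ketone 11 (not isolated)
Conditions: 8 (3 equiv), p-TsOH·H2O (0.5 mol %), toluene, sealed vessel, 90 °C; then NaOMe (5 mol %), MeOH, 0 °C to rt
Reagents that add atoms: 2-methoxypropene (8), COC(C)=C
Why: Saucy–Marbet sequence, in which acid-catalysed exchange gives the propargyl isopropenyl ether, a propargyl Claisen [3,3] shift gives the β-allenyl ketone, and catalytic methoxide moves the allene into conjugation as the (10E)-dienone, with the C5 stereocentre remote from every acidic site.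

Step 5
Reactants: 12 methyl (2E,5R,8E,10E)-2,8-dimethyl-12-oxo-5-(prop-1-en-2-yl)trideca-2,8,10-trienoate
Product: 15 methyl (2E)-2-methyl-4-[(1R)-2,2,4-trimethyl-3-[(1E)-3-oxobut-1-en-1-yl]cyclohex-3-en-1-yl]but-2-enoate, via tertiary C1 cation 13 (not isolated), via ring-closed C5 cation 14 (not isolated)
Conditions: conc. H2SO4 (96 %, 6 equiv), CH2Cl2, −15 to 0 °C, short contact; poured onto ice
Reagents that add atoms: none
Why: Markovnikov protonation of the isopropenyl group gives the tertiary C1 cation 13, C6 of the dienone alkene (C5=C6) bonds to it to give the tertiary C5 cation 14, and loss of the C6 proton delivers the tetrasubstituted ring alkene conjugated with the enone. The closest known reaction type is the sulfuric acid cyclization of pseudoionone to β-ionone and of pseudoirones to irones, where the same dienone alkene captures a tertiary cation that sits beside a C–H carbon. Ring A (C1 to C6) closes through a chair-like transition state, 6-endo with respect to the attacking alkene, with the enoate arm on C2 equatorial. No stereocentre is made: C2 is the limonene-derived centre and only has to survive, and C6 ends sp2. Three selectivities are needed and each has a handle in the substrate: ionization at the isopropenyl group alone (dienone and enoate are O-protonated and inert at carbon, and the strong acid protonates the 1,1-disubstituted alkene before it can act as a nucleophile toward the dienone), the β position of the ring alkene (conjugation makes it the thermodynamic sink under reversible protonation), and retention at C2 (a 1,2-hydride shift would place charge on C2 only two bonds from the O-protonated enoate, and cold, brief contact should keep ring closure ahead of it). Both C8=C9 isomers of 12 give the same cation 14, so the mixture from step 4 can be used.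

Step 6
Reactants: 15 methyl (2E)-2-methyl-4-[(1R)-2,2,4-trimethyl-3-[(1E)-3-oxobut-1-en-1-yl]cyclohex-3-en-1-yl]but-2-enoate; 16 vinylmagnesium bromide
Product: 17 methyl (2E)-4-[(1R)-3-[(1E)-3-hydroxy-3-methylpenta-1,4-dien-1-yl]-2,2,4-trimethylcyclohex-3-en-1-yl]-2-methylbut-2-enoate (both carbinol epimers)
Conditions: THF, −30 to 0 °C; aq. NH4Cl
Reagents that add atoms: vinylmagnesium bromide (16), C=C[Mg]Br
Why: Grignard 1,2-addition to the conjugated methyl ketone, kept cold so that the hindered α-methyl enoate is not attacked; the tertiary carbinol forms as both epimers and loses its stereocentre in step 7.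

Step 7
Reactants: 17 methyl (2E)-4-[(1R)-3-[(1E)-3-hydroxy-3-methylpenta-1,4-dien-1-yl]-2,2,4-trimethylcyclohex-3-en-1-yl]-2-methylbut-2-enoate; 18 triphenylphosphine hydrobromide
Product: 19 {(2E,4E)-5-[(5R)-5-[(2E)-4-methoxy-3-methyl-4-oxobut-2-en-1-yl]-2,6,6-trimethylcyclohex-1-en-1-yl]-3-methylpenta-2,4-dien-1-yl}triphenylphosphonium bromide
Conditions: MeOH, rt
Reagents that add atoms: triphenylphosphine hydrobromide (18), [Br-].[PH+](c1ccccc1)(c1ccccc1)c1ccccc1
Why: Acid ionization of the tertiary bis-allylic alcohol to a pentadienyl cation and capture by PPh3 at the unhindered primary terminus (allylic transposition, the standard entry to ionylidene-ethyl Wittig salts), with the methyl ester inert in methanol and the (2E,4E) salt expected to crystallize.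

Step 8
Reactants: 19 the C20 phosphonium bromide (2.2 equiv); 20 (2E,4E,6E)-2,7-dimethylocta-2,4,6-trienedial
Product: 24 (2R,2′R)-2,2′-bis[(2E)-4-methoxy-3-methyl-4-oxobut-2-en-1-yl]-β,β-carotene (all-E), via C20 ylide 21 (not isolated), via C30 monoaldehyde 22 (not isolated), via Z-containing diester mixture 23 (not isolated)
Conditions: NaOMe (2.3 equiv), MeOH/CH2Cl2, 0 °C to rt; aqueous wash, then n-heptane, reflux, N2, dark
Reagents that add atoms: (2E,4E,6E)-2,7-dimethylocta-2,4,6-trienedial (20), O=C/C(C)=C/C=C/C=C(C)/C=O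
Why: Twofold Wittig olefination of the dialdehyde with the semi-stabilized allylic ylide, followed by thermal equilibration in which the sterically hindered Z bonds at C11=C12 and C11′=C12′ relax to E and the all-E diester should crystallize; no stereocentre is involved.

Step 9
Reactants: 24 (2R,2′R)-2,2′-bis[(2E)-4-methoxy-3-methyl-4-oxobut-2-en-1-yl]-β,β-carotene
Product: 25 (2R,2′R)-2,2′-bis[(2E)-4-hydroxy-3-methylbut-2-en-1-yl]-β,β-carotene (all-E), the target
Conditions: i-Bu2AlH (6 equiv), CH2Cl2/THF, −78 to −30 °C; aq. KNaC4H4O6; Ar, dark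
Reagents that add atoms: none
Why: i-Bu2AlH 1,2-reduction of both α,β-unsaturated esters to the (E)-allylic alcohols at low temperature, a reduction to which the polyene, the alkene geometries and the two C2 stereocentres are inert.

Compound list
1 | (4R)-limonene 1,2-oxide, (4R)-1-methyl-4-(prop-1-en-2-yl)-7-oxabicyclo[4.1.0]heptane, cis/trans mixture | CC12OC1C[C@@H](CC2)C(C)=C | starting material
2 | (4R)-1-methyl-4-(prop-1-en-2-yl)cyclohexane-1,2-diol (not isolated) | CC1(O)C(O)C[C@@H](CC1)C(C)=C | intermediate
3 | (3R)-6-oxo-3-(prop-1-en-2-yl)heptanal | O=CC[C@@H](CCC(C)=O)C(C)=C | intermediate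
4 | methyl 2-(triphenylphosphoranylidene)propanoate | COC(=O)C(C)=P(c1ccccc1)(c1ccccc1)c1ccccc1 | starting material
5 | methyl (2E,5R)-2-methyl-8-oxo-5-(prop-1-en-2-yl)non-2-enoate | COC(=O)/C(C)=C/C[C@@H](CCC(C)=O)C(C)=C | intermediate
6 | ethynylmagnesium bromide | C#C[Mg]Br | starting material
7 | methyl (2E,5R)-8-hydroxy-2,8-dimethyl-5-(prop-1-en-2-yl)dec-2-en-9-ynoate (both C8 epimers) | COC(=O)/C(C)=C/C[C@@H](CCC(C)(O)C#C)C(C)=C | intermediate
8 | 2-methoxypropene | COC(C)=C | starting material
9 | methyl (2E,5R)-8-[(2-methoxypropan-2-yl)oxy]-2,8-dimethyl-5-(prop-1-en-2-yl)dec-2-en-9-ynoate, mixed ketal (not isolated) | COC(=O)/C(C)=C/C[C@@H](CCC(C)(OC(C)(C)OC)C#C)C(C)=C | intermediate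
10 | methyl (2E,5R)-2,8-dimethyl-5-(prop-1-en-2-yl)-8-(prop-1-en-2-yloxy)dec-2-en-9-ynoate, propargyl isopropenyl ether (not isolated) | COC(=O)/C(C)=C/C[C@@H](CCC(C)(OC(C)=C)C#C)C(C)=C | intermediate
11 | methyl (2E,5R)-2,8-dimethyl-12-oxo-5-(prop-1-en-2-yl)trideca-2,8,9-trienoate, allenyl ketone (not isolated) | COC(=O)/C(C)=C/C[C@@H](CCC(C)=C=CCC(C)=O)C(C)=C | intermediate
12 | methyl (2E,5R,8E,10E)-2,8-dimethyl-12-oxo-5-(prop-1-en-2-yl)trideca-2,8,10-trienoate (precursor of the key step; its 8Z isomer is carried along) | COC(=O)/C(C)=C/C[C@@H](CC/C(C)=C/C=C/C(C)=O)C(C)=C | intermediate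
13 | tertiary C1 cation from 12, carbonyl groups drawn unprotonated (not isolated) | COC(=O)/C(C)=C/C[C@@H](CC/C(C)=C/C=C/C(C)=O)[C+](C)C | intermediate
14 | ring-closed tertiary C5 cation, carbonyl groups drawn unprotonated (not isolated) | CC(=O)/C=C/C1[C+](C)CC[C@H](C/C=C(\C)C(=O)OC)C1(C)C | intermediate
15 | methyl (2E)-2-methyl-4-[(1R)-2,2,4-trimethyl-3-[(1E)-3-oxobut-1-en-1-yl]cyclohex-3-en-1-yl]but-2-enoate (product of the key step) | CC(=O)/C=C/C1=C(C)CC[C@H](C/C=C(\C)C(=O)OC)C1(C)C | intermediate
16 | vinylmagnesium bromide | C=C[Mg]Br | starting material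
17 | methyl (2E)-4-[(1R)-3-[(1E)-3-hydroxy-3-methylpenta-1,4-dien-1-yl]-2,2,4-trimethylcyclohex-3-en-1-yl]-2-methylbut-2-enoate (both carbinol epimers) | C=CC(C)(O)/C=C/C1=C(C)CC[C@H](C/C=C(\C)C(=O)OC)C1(C)C | intermediate
18 | triphenylphosphine hydrobromide | [Br-].[PH+](c1ccccc1)(c1ccccc1)c1ccccc1 | starting material
19 | {(2E,4E)-5-[(5R)-5-[(2E)-4-methoxy-3-methyl-4-oxobut-2-en-1-yl]-2,6,6-trimethylcyclohex-1-en-1-yl]-3-methylpenta-2,4-dien-1-yl}triphenylphosphonium bromide | [Br-].c1ccccc1[P+](c1ccccc1)(c1ccccc1)C/C=C(C)/C=C/C2=C(C)CC[C@H](C/C=C(\C)C(=O)OC)C2(C)C | intermediate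
20 | (2E,4E,6E)-2,7-dimethylocta-2,4,6-trienedial | O=C/C(C)=C/C=C/C=C(C)/C=O | starting material
21 | C20 ylide from 19 (not isolated) | c1ccccc1P(c1ccccc1)(c1ccccc1)=C/C=C(C)/C=C/C2=C(C)CC[C@H](C/C=C(\C)C(=O)OC)C2(C)C | intermediate
22 | methyl (2E)-2-methyl-4-[(1R)-2,2,4-trimethyl-3-[(1E,3E,7E,9E,11E)-3,7,12-trimethyl-13-oxotrideca-1,3,5,7,9,11-hexaen-1-yl]cyclohex-3-en-1-yl]but-2-enoate, C30 monoaldehyde, E/Z at the new C5=C6 chain bond (not isolated) | O=C/C(C)=C/C=C/C=C(\C)C=CC(/[H])=C(C)/C=C/C1=C(C)CC[C@H](C/C=C(\C)C(=O)OC)C1(C)C | intermediate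
23 | (2R,2′R)-2,2′-bis[(2E)-4-methoxy-3-methyl-4-oxobut-2-en-1-yl]-β,β-carotene, mixture of E/Z isomers at C11=C12 and C11′=C12′ (not isolated) | CC1=C(/C=C/C(C)=C(\[H])C=CC(/C)=C/C=C/C=C(\C)C=CC(/[H])=C(C)/C=C/C2=C(C)CC[C@H](C/C=C(\C)C(=O)OC)C2(C)C)C(C)(C)[C@@H](C/C=C(\C)C(=O)OC)CC1 | intermediate
24 | (2R,2′R)-2,2′-bis[(2E)-4-methoxy-3-methyl-4-oxobut-2-en-1-yl]-β,β-carotene, all-E | CC1=C(/C=C/C(C)=C/C=C/C(C)=C/C=C/C=C(C)/C=C/C=C(C)/C=C/C2=C(C)CC[C@H](C/C=C(\C)C(=O)OC)C2(C)C)C(C)(C)[C@@H](C/C=C(\C)C(=O)OC)CC1 | intermediate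
25 | (2R,2′R)-2,2′-bis[(2E)-4-hydroxy-3-methylbut-2-en-1-yl]-β,β-carotene, all-E | CC1=C(/C=C/C(C)=C/C=C/C(C)=C/C=C/C=C(C)/C=C/C=C(C)/C=C/C2=C(C)CC[C@H](C/C=C(\C)CO)C2(C)C)C(C)(C)[C@@H](C/C=C(\C)CO)CC1 | target

Total step count: 9
Longest linear sequence: 9 steps (1 to 25); compounds 4, 6, 8, 16, 18 and 20 are bought.

Steps most likely to fail

Step 5. What may go wrong: migration of hydride from C2 to the C1 cation, or reversible proton loss from C2, before the ring closes, which would erode the configuration at C2. The ring alkene may also move slowly into conjugation, and forcing it means longer acid contact. The fallback sets out from 7 and comes back at 15. It closes the ring one stage earlier on an aldehyde, where the alkene position is corrected by base, so acid contact is limited to the closure itself; the cation is of the same kind, so this does not remove the hydride-shift risk. Meyer–Schuster rearrangement of 7 (VO(OSiPh3)3 cat., xylene, 130 °C) should give the enal methyl (2E,5R,8E)-2,8-dimethyl-10-oxo-5-(prop-1-en-2-yl)deca-2,8-dienoate F1. Condensation with aniline (MgSO4, Et2O) gives the N-phenyl imine methyl (2E,5R,8E)-2,8-dimethyl-10-(phenylimino)-5-(prop-1-en-2-yl)deca-2,8-dienoate F2. Addition to conc. H2SO4 at −20 °C, hydrolysis on ice and brief NaOMe/MeOH treatment (the classical citral to β-cyclocitral protocol) should give the ring aldehyde methyl (2E)-4-[(1R)-3-formyl-2,2,4-trimethylcyclohex-3-en-1-yl]-2-methylbut-2-enoate F3. Claisen–Schmidt condensation with acetone (NaOMe, acetone, reflux) then returns to 15.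

Step 4. What may go wrong: acid-promoted hydration or migration of the isopropenyl double bond during the hot ketal exchange, or incomplete conjugation of the allene. The fallback sets out from 7 and comes back at 12 by way of 11. It is the acid-free Kimel–Cope variant of the Carroll rearrangement. Acetoacetylation of 7 with 2,2,6-trimethyl-4H-1,3-dioxin-4-one (xylene, 130 °C) gives the acetoacetate methyl (2E,5R)-2,8-dimethyl-8-[(3-oxobutanoyl)oxy]-5-(prop-1-en-2-yl)dec-2-en-9-ynoate F4. Heating with Al(OiPr)3 (cat.) at 160 °C induces the [3,3] shift to the allenyl β-keto acid (8R,11E)-2-acetyl-12-methoxy-5,11-dimethyl-12-oxo-8-(prop-1-en-2-yl)dodeca-3,4,10-trienoic acid F5, which loses CO2 to give allenyl ketone 11. The NaOMe treatment of step 4 then completes the way to 12.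

Step 6. What may go wrong: attack of the strongly basic vinyl Grignard reagent on the methyl ester, or enolization of the methyl ketone. The fallback sets out from 15 and comes back at 17. The two carbons are brought in as an alkyne: ethynylmagnesium bromide 6 (THF, 0 °C), which is smaller and less basic, should give the ethynyl carbinol methyl (2E)-4-[(1R)-3-[(1E)-3-hydroxy-3-methylpent-1-en-4-yn-1-yl]-2,2,4-trimethylcyclohex-3-en-1-yl]-2-methylbut-2-enoate F6. Semihydrogenation over Pd/CaCO3 poisoned with Pb(OAc)2 (quinoline, H2, hexane) then gives 17.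

Further compounds
F1 | step 5 | methyl (2E,5R,8E)-2,8-dimethyl-10-oxo-5-(prop-1-en-2-yl)deca-2,8-dienoate | COC(=O)/C(C)=C/C[C@@H](CC/C(C)=C/C=O)C(C)=C
F2 | step 5 | methyl (2E,5R,8E)-2,8-dimethyl-10-(phenylimino)-5-(prop-1-en-2-yl)deca-2,8-dienoate | COC(=O)/C(C)=C/C[C@@H](CC/C(C)=C/C=N/c1ccccc1)C(C)=C
F3 | step 5 | methyl (2E)-4-[(1R)-3-formyl-2,2,4-trimethylcyclohex-3-en-1-yl]-2-methylbut-2-enoate | O=CC1=C(C)CC[C@H](C/C=C(\C)C(=O)OC)C1(C)C
F4 | step 4 | methyl (2E,5R)-2,8-dimethyl-8-[(3-oxobutanoyl)oxy]-5-(prop-1-en-2-yl)dec-2-en-9-ynoate | COC(=O)/C(C)=C/C[C@@H](CCC(C)(OC(=O)CC(C)=O)C#C)C(C)=C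
F5 | step 4 | (8R,11E)-2-acetyl-12-methoxy-5,11-dimethyl-12-oxo-8-(prop-1-en-2-yl)dodeca-3,4,10-trienoic acid | COC(=O)/C(C)=C/C[C@@H](CCC(C)=C=CC(C(C)=O)C(O)=O)C(C)=C
F6 | step 6 | methyl (2E)-4-[(1R)-3-[(1E)-3-hydroxy-3-methylpent-1-en-4-yn-1-yl]-2,2,4-trimethylcyclohex-3-en-1-yl]-2-methylbut-2-enoate | C#CC(C)(O)/C=C/C1=C(C)CC[C@H](C/C=C(\C)C(=O)OC)C1(C)C
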